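**Plan**
- Retrosynthesis cuts, in order: the acetate O–acyl bond; the C8–O bond (hydration of a C7=C8 alkene); the C9–C10 bond while C2 is re-joined to C7 (oxy-Cope retron); the C7–C8 bond (alkenyl metal + ketone); the C5–C6 and C2–C7 bonds (Diels–Alder).
- Enabling feature: rings A/B are cis-fused (H-5 and CH3-20 on one face) and the C9 chain is trans to CH3-20. This is the signature of a boat [3,3] shift in a 2-alkenylbicyclo[2.2.2]oct-5-en-2-ol in which C2–C7 is a temporary bridge bond and C7 carries a temporary oxygen.
- Forward: ring A enters as a cyclohexadiene; a Diels–Alder reaction builds the bridged bicycle; the side-chain fragment (C8, C9, C11–C17) is joined at C7; the oxy-Cope shift opens the bicycle and closes ring B through C9–C10, leaving ring A with a C1=C2 bond.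
- Helpers removed afterwards: the C7 oxygen (as enol triflate, reduced), the C1=C2 bond (hydrogenated), the benzyl ether.
- Stereochemistry: C13 from (S)-citronellol; C5 from the catalytic asymmetric Diels–Alder; C10 and C9 relayed from C5 and from the E alkene in the [3,3] shift; C8 by oxygenation on the convex α face.

Key step: step 11

Remark: labdane numbering is used (ring A = C1–C5, C10; ring B = C5–C10; chain C11–C16; C17 on C8; C18/C19 on C4; C20 on C10). Read this way the target SMILES has H-5 and CH3-20 on the same face, i.e. a cis-fused decalin with (5S,8R,9R,10R,13S) configuration, and the route is built for that isomer.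
Assumption: 2,4,4-trimethylcyclohex-2-en-1-one (1) is taken as a catalogue compound.

**Fragment 1 (bicyclic ketone)**

Step 1
Reactants: 1 2,4,4-trimethylcyclohex-2-en-1-one
Product: 3 4,4,6-trimethylcyclohexa-1,5-dien-1-yl trifluoromethanesulfonate, via lithium dienolate 2 (not isolated)
Conditions: LiN(i-Pr)2, THF, −78 °C; then PhNTf2, −78 °C to 0 °C
Reagents that add atoms: N-phenylbis(trifluoromethanesulfonimide), O=S(=O)(N(c1ccccc1)S(=O)(=O)C(F)(F)F)C(F)(F)F
Why: Kinetic deprotonation at the only enolisable position (C6, since C4 is quaternary) and O-triflation of the cross-conjugated dienolate give the dienyl triflate (enol triflate formation).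

Step 2
Reactants: 3 4,4,6-trimethylcyclohexa-1,5-dien-1-yl trifluoromethanesulfonate
Product: 4 2,6,6-trimethylcyclohexa-1,3-diene
Conditions: Pd(OAc)2 (cat.), PPh3, HCO2H, Bu3N, DMF, 60 °C
Reagents that add atoms: none
Why: Palladium-catalysed formate reduction of the vinyl triflate replaces OTf by H without moving the diene, so the methyl sits on the internal diene carbon next to the terminus that adjoins the gem-dimethyl carbon.

Step 3
Reactants: 4 2,6,6-trimethylcyclohexa-1,3-diene; 5 acrolein
Product: 6 (1R,2R,4S)-5,8,8-trimethylbicyclo[2.2.2]oct-5-ene-2-carbaldehyde (endo aldehyde)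
Conditions: (5S)-5-benzyl-2,2,3-trimethylimidazolidin-4-one hydrochloride (20 mol %), MeCN/H2O 95:5, rt
Reagents that add atoms: none
Why: Organocatalytic Diels–Alder reaction by iminium activation, in which the acrolein CH2 bonds to the diene terminus next to the methyl-bearing carbon ("para" orientation, also the sterically matched one), the endo transition state is preferred and the benzyl group of the (5S)-catalyst shields one face of the (E)-iminium ion, so that the (1R,2R,4S) adduct is expected; the minor exo adduct, which would lead to the antipodal ketone, is removed by chromatography.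

Step 4
Reactants: 6 (1R,2R,4S)-5,8,8-trimethylbicyclo[2.2.2]oct-5-ene-2-carbaldehyde
Product: 8 (1R,4S)-5,8,8-trimethylbicyclo[2.2.2]oct-5-en-2-one, via hydroperoxy aldehyde 7 (not isolated)
Conditions: Cu(OAc)2 (cat.), 2,2'-bipyridine, DABCO, O2 (1 atm), DMF, 40 °C
Reagents that add atoms: dioxygen, O=O
Why: Copper-catalysed aerobic oxidative deformylation of an α-branched aldehyde: the enol is oxygenated at C2 and the α-hydroperoxy aldehyde fragments to the ketone and formic acid, leaving the bridgehead stereocentres untouched.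

**Fragment 2 (alkenyl iodide)**

Step 5
Reactants: 9 (S)-citronellol
Product: 11 benzyl (S)-citronellyl ether, via sodium (S)-citronellolate 10 (not isolated)
Conditions: NaH, BnBr, Bu4NI (cat.), THF, 0 °C to rt
Reagents that add atoms: benzyl bromide, BrCc1ccccc1
Why: Williamson ether synthesis protects the primary alcohol as a group that survives organolithium, hydride and base and is removed in step 14.

Step 6
Reactants: 11 benzyl (S)-citronellyl ether
Product: 13 (4S)-6-(benzyloxy)-4-methylhexanal, via ozonide 12 (not isolated)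
Conditions: O3, CH2Cl2, −78 °C; then PPh3, −78 °C to rt
Reagents that add atoms: ozone, [O-][O+]=O
Why: Ozonolysis of the trisubstituted alkene with reductive work-up gives the aldehyde whose carbonyl carbon becomes C9; the C13 stereocentre is remote and untouched.

Step 7
Reactants: 13 (4S)-6-(benzyloxy)-4-methylhexanal
Product: 14 ({[(3S)-7,7-dibromo-3-methylhept-6-en-1-yl]oxy}methyl)benzene
Conditions: CBr4, PPh3, CH2Cl2, 0 °C
Reagents that add atoms: carbon tetrabromide, BrC(Br)(Br)Br
Why: First stage of the Corey–Fuchs reaction (Wittig olefination by the ylide Ph3P=CBr2 formed in the flask) adds the carbon that becomes C8.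

Step 8
Reactants: 14 ({[(3S)-7,7-dibromo-3-methylhept-6-en-1-yl]oxy}methyl)benzene
Product: 16 ({[(3S)-3-methyloct-6-yn-1-yl]oxy}methyl)benzene, via lithium acetylide 15 (not isolated)
Conditions: n-BuLi (2.1 equiv), THF, −78 °C to 0 °C; then MeI, −78 °C to rt
Reagents that add atoms: iodomethane, CI
Why: Second stage of the Corey–Fuchs reaction (bromine–lithium exchange, Fritsch–Buttenberg–Wiechell shift, deprotonation) gives the lithium acetylide, whose methylation installs C17.

Step 9
Reactants: 16 ({[(3S)-3-methyloct-6-yn-1-yl]oxy}methyl)benzene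
Product: 18 ({[(3S,6E)-7-iodo-3-methyloct-6-en-1-yl]oxy}methyl)benzene, via alkenylzirconocene chloride 17 (not isolated)
Conditions: Cp2Zr(H)Cl (excess), THF, rt to 50 °C; then I2, 0 °C
Reagents that add atoms: iodine, II
Why: Hydrozirconation (syn addition of Zr–H) of the methyl alkyne puts zirconium on the less hindered methyl-bearing carbon after equilibration with excess reagent, and iodinolysis with retention gives the (E)-2-iodo-2-alkene with the chain trans to iodine; the minor regioisomer is removed by chromatography.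

**Union and endgame**

Step 10
Reactants: 18 ({[(3S,6E)-7-iodo-3-methyloct-6-en-1-yl]oxy}methyl)benzene; 8 (1R,4S)-5,8,8-trimethylbicyclo[2.2.2]oct-5-en-2-one
Product: 21 (1R,2S,4S)-2-[(2E,6S)-8-(benzyloxy)-6-methyloct-2-en-2-yl]-5,8,8-trimethylbicyclo[2.2.2]oct-5-en-2-ol, via alkenyllithium 19 (not isolated), via alkenylcerium dichloride 20 (not isolated)
Conditions: t-BuLi (2 equiv), Et2O, −78 °C; CeCl3 (anhydrous), THF, −78 °C; then 8, −78 °C to −20 °C; aqueous work-up
Reagents that add atoms: none
Why: Iodine–lithium exchange with retention of alkene geometry, transmetalation to the less basic organocerium reagent (suppresses enolisation) and 1,2-addition from the face of the etheno bridge, which is less hindered than the face of the ethano-bridge methylene, form the C7–C8 bond and place the alkenyl group syn to the ring double bond as the [3,3] shift requires.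

Step 11
Reactants: 21 (1R,2S,4S)-2-[(2E,6S)-8-(benzyloxy)-6-methyloct-2-en-2-yl]-5,8,8-trimethylbicyclo[2.2.2]oct-5-en-2-ol
Product: 24 cis-fused enol triflate (15-benzyloxy-5,10-cis-labda-1,7-dien-7-yl trifluoromethanesulfonate), via potassium alkoxide 22 (not isolated), via potassium enolate 23 (not isolated)
Conditions: KH, 18-crown-6, THF, 0 °C to rt; then PhNTf2, −78 °C to 0 °C
Reagents that add atoms: N-phenylbis(trifluoromethanesulfonimide), O=S(=O)(N(c1ccccc1)S(=O)(=O)C(F)(F)F)C(F)(F)F
Why: Deprotonation gives alkoxide 22, whose 1,5-diene (C9=C8–C7–C2–C1=C10) undergoes an anionic oxy-Cope [3,3] sigmatropic shift that breaks the C2–C7 bridge bond and forms C9–C10 to give enolate 23, which PhNTf2 traps on oxygen. The closest known reaction type is the anionic oxy-Cope rearrangement of 2-alkenylbicyclo[2.2.2]oct-5-en-2-ols to cis-fused octalones, with enolate triflation in the same flask. Ring B (C5–C6–C7–C8–C9–C10) is closed by sigmatropic reorganisation through the boat transition state that the bicycle imposes, not by a chain cyclisation, and ring A is the former cyclohexadiene ring, now with a C1=C2 bond. C10 is bonded on the alkene face turned toward the carbinol bridge, which puts C9 cis to C6 across C5–C10 and hence CH3-20 cis to H-5 (cis fusion, relayed from C5); C9 is set by the E geometry of C8=C9, whose outward substituent C11 ends up trans to CH3-20. The step needs the alkenyl group syn to the C1=C10 bridge (secured in step 10) and a [3,3] shift that is faster than alkoxide fragmentation, which the crown-ether-separated potassium alkoxide and the release of bicyclic strain favour; the triflate fixes the regiodefined C7=C8 enolate.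

Step 12
Reactants: 24 cis-fused enol triflate
Product: 25 15-benzyloxy-5,10-cis-labda-1,7-diene
Conditions: Pd(OAc)2 (cat.), PPh3, HCO2H, Bu3N, DMF, 60 °C
Reagents that add atoms: none
Why: Palladium-catalysed formate reduction of the enol triflate removes the temporary C7 oxygen and leaves the C7=C8 trisubstituted alkene regiospecifically, with no stereocentre touched.

Step 13
Reactants: 25 15-benzyloxy-5,10-cis-labda-1,7-diene
Product: 27 (5S,8R,9R,10R,13S)-15-benzyloxy-5,10-cis-labd-1-en-8-ol, via tertiary hydroperoxide 26 (not isolated)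
Conditions: Mn(dpm)3 (cat.), PhSiH3, O2 (1 atm), i-PrOH/CH2Cl2, 0 °C to rt; then PPh3
Reagents that add atoms: dioxygen, O=O
Why: Mukaiyama hydration by metal-hydride hydrogen-atom transfer puts H on C7 and the radical on tertiary C8 (the 1,2-disubstituted C1=C2 bond reacts much more slowly), and O2 is expected to be captured on the α face, away from the axial C1 of ring A that covers the β face of C8, giving the 8-OH cis to CH3-20; PPh3 reduces the hydroperoxide.

Step 14
Reactants: 27 (5S,8R,9R,10R,13S)-15-benzyloxy-5,10-cis-labd-1-en-8-ol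
Product: 28 (5S,8R,9R,10R,13S)-5,10-cis-labdane-8,15-diol
Conditions: H2 (1 atm), 10% Pd/C, EtOAc/EtOH, rt
Reagents that add atoms: none
Why: Heterogeneous hydrogenation saturates the C1=C2 bond (no new stereocentre) and hydrogenolyses the benzyl ether in the same operation.

Step 15
Reactants: 28 (5S,8R,9R,10R,13S)-5,10-cis-labdane-8,15-diol
Product: 29 target, (3S)-5-[(1R,2R,4aS,8aR)-2-hydroxy-2,5,5,8a-tetramethyldecahydronaphthalen-1-yl]-3-methylpentyl acetate
Conditions: Ac2O, pyridine, DMAP (cat.), CH2Cl2, 0 °C
Reagents that add atoms: acetic anhydride, CC(=O)OC(C)=O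
Why: Selective acetylation of the primary alcohol; the hindered tertiary 8-OH does not react under these conditions.

**Compound list**

1 | 2,4,4-trimethylcyclohex-2-en-1-one | CC1=CC(C)(C)CCC1=O | starting material
2 | lithium 4,4,6-trimethylcyclohexa-1,5-dien-1-olate | [Li+].[O-]C1=CCC(C)(C)C=C1C | intermediate (not isolated)
3 | 4,4,6-trimethylcyclohexa-1,5-dien-1-yl trifluoromethanesulfonate | CC1=CC(C)(C)CC=C1OS(=O)(=O)C(F)(F)F | intermediate
4 | 2,6,6-trimethylcyclohexa-1,3-diene | CC1=CC(C)(C)CC=C1 | intermediate
5 | acrolein | C=CC=O | starting material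
6 | (1R,2R,4S)-5,8,8-trimethylbicyclo[2.2.2]oct-5-ene-2-carbaldehyde | O=C[C@@H]1C[C@H]2C(C)(C)C[C@@H]1C=C2C | intermediate
7 | (1R,4S)-2-hydroperoxy-5,8,8-trimethylbicyclo[2.2.2]oct-5-ene-2-carbaldehyde (C2 not defined) | O=CC1(OO)C[C@H]2C(C)(C)C[C@@H]1C=C2C | intermediate (not isolated)
8 | (1R,4S)-5,8,8-trimethylbicyclo[2.2.2]oct-5-en-2-one | O=C1C[C@H]2C(C)(C)C[C@@H]1C=C2C | intermediate
9 | (S)-citronellol | OCC[C@@H](C)CCC=C(C)C | starting material
10 | sodium (S)-citronellolate | [Na+].[O-]CC[C@@H](C)CCC=C(C)C | intermediate (not isolated)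
11 | benzyl (S)-citronellyl ether, ({[(3S)-3,7-dimethyloct-6-en-1-yl]oxy}methyl)benzene | C(c1ccccc1)OCC[C@@H](C)CCC=C(C)C | intermediate
12 | 3-[(3S)-5-(benzyloxy)-3-methylpentyl]-5,5-dimethyl-1,2,4-trioxolane (ozonide) | C(c1ccccc1)OCC[C@@H](C)CCC1OOC(C)(C)O1 | intermediate (not isolated)
13 | (4S)-6-(benzyloxy)-4-methylhexanal | C(c1ccccc1)OCC[C@@H](C)CCC=O | intermediate
14 | ({[(3S)-7,7-dibromo-3-methylhept-6-en-1-yl]oxy}methyl)benzene | C(c1ccccc1)OCC[C@@H](C)CCC=C(Br)Br | intermediate
15 | lithium acetylide of (5S)-7-(benzyloxy)-5-methylhept-1-yne | C(c1ccccc1)OCC[C@@H](C)CCC#C[Li] | intermediate (not isolated)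
16 | ({[(3S)-3-methyloct-6-yn-1-yl]oxy}methyl)benzene | C(c1ccccc1)OCC[C@@H](C)CCC#CC | intermediate
17 | (E)-alkenylzirconocene chloride (Zr on C8, chain trans to Zr) | C(c1ccccc1)OCC[C@@H](C)CC/C=C(\C)[Zr](Cl)(C1C=CC=C1)C1C=CC=C1 | intermediate (not isolated)
18 | ({[(3S,6E)-7-iodo-3-methyloct-6-en-1-yl]oxy}methyl)benzene | C(c1ccccc1)OCC[C@@H](C)CC/C=C(\C)I | intermediate
19 | alkenyllithium from 18 (geometry retained) | C(c1ccccc1)OCC[C@@H](C)CC/C=C(\C)[Li] | intermediate (not isolated)
20 | alkenylcerium dichloride from 19 | C(c1ccccc1)OCC[C@@H](C)CC/C=C(\C)[Ce](Cl)Cl | intermediate (not isolated)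
21 | (1R,2S,4S)-2-[(2E,6S)-8-(benzyloxy)-6-methyloct-2-en-2-yl]-5,8,8-trimethylbicyclo[2.2.2]oct-5-en-2-ol | O[C@@]1(/C(C)=C/CC[C@H](C)CCOCc3ccccc3)C[C@H]2C(C)(C)C[C@@H]1C=C2C | intermediate
22 | potassium alkoxide of 21 | [K+].[O-][C@@]1(/C(C)=C/CC[C@H](C)CCOCc3ccccc3)C[C@H]2C(C)(C)C[C@@H]1C=C2C | intermediate (not isolated)
23 | potassium C7=C8 enolate of the cis-fused 7-ketone (C5, C9, C10 as in the target) | C(c1ccccc1)OCC[C@@H](C)CC[C@@H]2[C@]3(C)C=CCC(C)(C)[C@@H]3CC([O-])=C2C.[K+] | intermediate (not isolated)
24 | 15-benzyloxy-5,10-cis-labda-1,7-dien-7-yl trifluoromethanesulfonate (H-5 and CH3-20 cis, C11 trans to CH3-20, 13S) | C(c1ccccc1)OCC[C@@H](C)CC[C@@H]2[C@]3(C)C=CCC(C)(C)[C@@H]3CC(OS(=O)(=O)C(F)(F)F)=C2C | intermediate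
25 | 15-benzyloxy-5,10-cis-labda-1,7-diene (same configuration as 24) | C(c1ccccc1)OCC[C@@H](C)CC[C@@H]2[C@]3(C)C=CCC(C)(C)[C@@H]3CC=C2C | intermediate
26 | 15-benzyloxy-5,10-cis-labd-1-en-8-yl hydroperoxide (8-OOH cis to CH3-20) | C(c1ccccc1)OCC[C@@H](C)CC[C@@H]2[C@]3(C)C=CCC(C)(C)[C@@H]3CC[C@@]2(C)OO | intermediate (not isolated)
27 | (5S,8R,9R,10R,13S)-15-benzyloxy-5,10-cis-labd-1-en-8-ol | C(c1ccccc1)OCC[C@@H](C)CC[C@@H]2[C@]3(C)C=CCC(C)(C)[C@@H]3CC[C@@]2(C)O | intermediate
28 | (5S,8R,9R,10R,13S)-5,10-cis-labdane-8,15-diol | OCC[C@@H](C)CC[C@@H]1[C@]2(C)CCCC(C)(C)[C@@H]2CC[C@@]1(C)O | intermediate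
29 | (3S)-5-[(1R,2R,4aS,8aR)-2-hydroxy-2,5,5,8a-tetramethyldecahydronaphthalen-1-yl]-3-methylpentyl acetate | CC(=O)OCC[C@@H](C)CC[C@@H]1[C@]2(C)CCCC(C)(C)[C@@H]2CC[C@@]1(C)O | target

**Step count and risks**

Total steps: 15 (fragment 1: steps 1–4; fragment 2: steps 5–9; union and endgame: steps 10–15).
Longest linear sequence: 11 steps (steps 5–15, from (S)-citronellol).

The three steps most likely to fail:

Step 11. The [3,3] shift must join a fully substituted alkene carbon (C10) to a substituted alkenyl terminus (C9). If it is slow, fragmentation of the alkoxide without C9–C10 bonding, or incomplete O-triflation of the hindered enolate, may take over. The fallback separates the rearrangement from the anionic regime and from the trapping. It sets out from 21: silylation (TMSCl, imidazole, DMF) gives the trimethylsilyl ether F1. Heating in degassed toluene in a sealed tube (about 230 °C) effects the neutral siloxy-Cope shift to the trimethylsilyl enol ether F2. MeLi (THF, 0 °C) releases the regiodefined lithium enolate F3, and PhNTf2 converts it to 24, where the route is rejoined.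

Step 13. Capture of the planar C8 radical by O2 may show poor facial selectivity (giving the C8 epimer), and hydrogen-atom transfer to the C1=C2 bond may compete. The fallback replaces the radical hydration by a concerted oxygen transfer followed by hydride opening. It sets out from 25: mCPBA (NaHCO3, CH2Cl2, 0 °C) is expected to epoxidise the more nucleophilic trisubstituted alkene on the convex α face, giving the 7α,8α-epoxide F4. LiEt3BH (THF, reflux) delivers hydride to the secondary C7 and leaves the oxygen on C8, which gives 27, where the route is rejoined.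

Step 3. The diene terminus next to the gem-dimethyl carbon may react too slowly with the iminium ion, and exo adduct that is not removed lowers the enantiomeric purity of 8. The fallback uses Lewis-acid catalysis and an ester in place of the aldehyde. It sets out from 4: Diels–Alder reaction with 2,2,2-trifluoroethyl acrylate, catalysed by the chiral oxazaborolidinium triflimide made from α,α-diphenylprolinol, o-tolylboronic acid and Tf2NH (the enantiomer of the catalyst that delivers the (1R,2R,4S) adduct), gives the endo ester F5. Enolate hydroxylation (LiN(i-Pr)2, then O2 and P(OEt)3) gives the α-hydroxy ester F6, LiAlH4 gives the diol F7, and NaIO4 cleaves it to 8, where the route is rejoined.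

**Further compounds**

F1 | step 11 | trimethylsilyl ether of 21 | C[Si](C)(C)O[C@@]1(/C(C)=C/CC[C@H](C)CCOCc3ccccc3)C[C@H]2C(C)(C)C[C@@H]1C=C2C
F2 | step 11 | trimethylsilyl enol ether (C7=C8) of the cis-fused 7-ketone | C(c1ccccc1)OCC[C@@H](C)CC[C@@H]2[C@]3(C)C=CCC(C)(C)[C@@H]3CC(O[Si](C)(C)C)=C2C
F3 | step 11 | lithium C7=C8 enolate of the cis-fused 7-ketone | C(c1ccccc1)OCC[C@@H](C)CC[C@@H]2[C@]3(C)C=CCC(C)(C)[C@@H]3CC([O-])=C2C.[Li+]
F4 | step 13 | 15-benzyloxy-7α,8α-epoxy-5,10-cis-labd-1-ene | C(c1ccccc1)OCC[C@@H](C)CC[C@@H]2[C@]3(C)C=CCC(C)(C)[C@@H]3C[C@H]4O[C@]42C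
F5 | step 3 | 2,2,2-trifluoroethyl (1R,2R,4S)-5,8,8-trimethylbicyclo[2.2.2]oct-5-ene-2-carboxylate | O=C(OCC(F)(F)F)[C@@H]1C[C@H]2C(C)(C)C[C@@H]1C=C2C
F6 | step 3 | 2,2,2-trifluoroethyl (1R,4S)-2-hydroxy-5,8,8-trimethylbicyclo[2.2.2]oct-5-ene-2-carboxylate (C2 not defined) | O=C(OCC(F)(F)F)C1(O)C[C@H]2C(C)(C)C[C@@H]1C=C2C
F7 | step 3 | (1R,4S)-2-(hydroxymethyl)-5,8,8-trimethylbicyclo[2.2.2]oct-5-en-2-ol (C2 not defined) | OCC1(O)C[C@H]2C(C)(C)C[C@@H]1C=C2C
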